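I began with the easy step: in each earlier run the last reading, at 20.0 min, was the highest, 26%, 36% and 25% of the substrate charged, so I looked for a steady climb.

| flask | substrate | coupling partner | remark | time |
|---|---|---|---|---|
| midnight | 0.20 M | 0.42 M | run made earlier |  |
| summer | 0.20 M | 0.66 M | run made earlier |  |
| dawn | 0.10 M | 0.30 M | run made earlier |  |
| flask | 0.20 M | 0.300 M |  | 25 min |

| run | time / min | target / % |
|---|---|---|
| midnight | 6.00 | 4 |
| midnight | 10.0 | 16 |
| midnight | 15.0 | 20 |
| midnight | 20.0 | 26 |
| summer | 6.00 | 11 |
| summer | 10.0 | 22 |
| summer | 15.0 | 26 |
| summer | 20.0 | 36 |
| dawn | 6.00 | 7 |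
| dawn | 10.0 | 12 |
| dawn | 15.0 | 23 |
| dawn | 20.0 | 25 |

(standard deviation of a reading: 2 percentage points)

- the numbers in the tables scatter by 2 percentage points (one standard deviation)

- time up to 25 min at which target stands highest
- the amount of target, in percent of the substrate charged, at that time

I held the coupling partner at its mean, a pseudo-first-order reckoning. The last reading of each run then gives a constant, scatter included, as −ln(unreacted fraction) over mean partner and time: 0.0382 M⁻¹ min⁻¹, 0.0358 M⁻¹ min⁻¹ and 0.0500 M⁻¹ min⁻¹, with mean 0.0413 M⁻¹ min⁻¹. For the flask, a first pass with undiminished partner puts target at 26.7%, so I reckoned the partner's mean at 91.1% of its charge, counting its use for target and nothing else. That gives N = 0.282: the conversion number, constant times mean partner times time, counts the substrate lifetimes the flask has had.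

I reckoned target as one minus exp(−N), 24.6%, and N grows with time, so I put the highest point at 25 min. Exact integration of the same one-step law gives 24.6%, so within that law the mean cost far less than the scatter.

One number was not quite enough: the constant read from dawn stands above the other two, and dawn shares the flask's 0.300 M of partner, though at a different charge of substrate. Dawn's constant puts the flask at 29.0%, so I committed to the span from 24.6% to 29.0%.

The forecast gave 25% at 25 min, since the target is “still rising at 20 min in all three runs”. The flask gave 27.0% at 25.0 min, inside my span.

    substrate ⇌ reactive form (K = 1.90, k = 0.0431 min⁻¹)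
    coupling partner + reactive form → target (k = 0.543 M⁻¹ min⁻¹)
    coupling partner ⇌ dormant form (K = 3.67, k = 0.0893 min⁻¹)
    substrate + reactive form → side product (k = 0.0531 M⁻¹ min⁻¹)

I carried N to the same flask read at 1.0 h, with the charges held. A first pass puts target at 52.5%, the partner's mean at 82.5% of its charge, and N at 0.614, so I reckoned 45.9%. That flask held 47.8% of target. N speaks for target, not substrate: my reckoning leaves 54.1% of the substrate, where that flask held 18.1%, with 22.9% standing as reactive form.

The runs are simulated with made-up constants; the scatter is artificial.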